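**Plan**

Numbering: pyranone O1, C2(=O), C3=C4, C5, C6; side chain C1'=C2', C3', C4'(OAc), C5', C6'(OH), C7', C8'(OH), C9', C10'(Ph). The target is read as 6S, 1'E, 4'R, 6'R, 8'R.
Cuts, in retrosynthetic order: the two silyl ethers; C1'=C2' (cross-metathesis of a 6-vinylpyranone with a C2'–C10' terminal alkene); C3'–C4' (allylation of a C4' aldehyde); C9'–C10' (benzylidene Wittig, then hydrogenation); last, C4' and C9' are tied through oxygen into an oxepanone, the Baeyer–Villiger product of a six-membered ketone.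
Enabling feature: C4'–C5'–C6'(O)–C7'–C8'(O)–C9' with its syn-diol is the carbocycle of meso cis-3,5-bis(silyloxy)cyclohexanone opened at the ring bond C4'–C9' (carbonyl carbon = C4', migrating methylene = C9').
Forward: triol → meso ketone → oxepanone (ring expansion; the only ring made on the chain, opened in the next step) → growth at C9', then at C4' → acetate → union with the pyranone (ring made separately by ring-closing metathesis) → desilylation.
Stereochemistry: C6'/C8' syn from the all-cis triol, their absolute sense from the catalyst's choice between the two enantiotopic α-methylenes; C4' (R) and C6 (S) from reagent-controlled allylborations with antipodal Ipc2B-allyl reagents; the E-alkene from cross-metathesis.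

Key step: step 3

Assumption: which antipode of the scandium ligand makes the C9' methylene migrate in this substrate cannot be predicted with confidence; both antipodes are equally accessible (from L- or D-pipecolic acid) and the one that leads to (4R,6S)-4 is taken. Abbreviations: TBS = tert-butyldimethylsilyl, TBSO = tert-butyldimethylsilyloxy, Ipc = isopinocampheyl.

**Route**

Step 1
Reactants: 1 cis,cis-cyclohexane-1,3,5-triol
Product: 2 all-cis-3,5-bis(TBSO)cyclohexan-1-ol (meso)
Conditions: TBSCl (2.0 equiv), imidazole, DMF, 0 °C to rt; mono- and tris-silyl ethers separated and recycled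
Reagents that add atoms: tert-butyldimethylsilyl chloride, CC(C)(C)[Si](C)(C)Cl
Why: Statistical silylation of three equivalent hydroxyls, in which the bis-ether should dominate at two equivalents and, being meso, is a single compound.

Step 2
Reactants: 2 all-cis-3,5-bis(TBSO)cyclohexan-1-ol
Product: 3 meso cis-3,5-bis(TBSO)cyclohexan-1-one [(3R,5S)]
Conditions: Dess–Martin periodinane, CH2Cl2, 0 °C to rt
Reagents that add atoms: none
Why: Dess–Martin oxidation of a secondary alcohol under non-basic conditions, which avoids the β-elimination of silanol that a β-silyloxy ketone risks with amine bases.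

Step 3
Reactants: 3 meso cis-3,5-bis(TBSO)cyclohexan-1-one
Product: 4 (4R,6S)-4,6-bis(TBSO)oxepan-2-one
Conditions: Sc(OTf)3 (10 mol %), chiral C2-symmetric N,N'-dioxide ligand (bis-N-oxide of 1,3-bis[2-(2,6-diisopropylphenylcarbamoyl)piperidin-1-yl]propane, 10 mol %), mCPBA (1.2 equiv), EtOAc, −20 °C
Reagents that add atoms: meta-chloroperbenzoic acid, O=C(OO)c1cccc(Cl)c1
Why: Baeyer–Villiger oxidation: the scandium-bound ketone adds the peracid to give a Criegee adduct, and the α-methylene that lies antiperiplanar to the O–O bond migrates from carbon to oxygen as 3-chlorobenzoate leaves. The closest known reactions are the Sc(OTf)3/N,N'-dioxide-catalysed and monooxygenase-mediated desymmetrising Baeyer–Villiger oxidations of 4-substituted and cis-3,5-dialkylcyclohexanones. The seven-membered ring arises by ring expansion (a 1,2-shift that inserts oxygen into the C4'–C9' bond), not by a cyclisation. No new sp3 centre is made, but C6' and C8' become stereogenic with defined absolute configuration because the chiral ligand sphere around trivalent scandium decides which of the two enantiotopic methylenes migrates. Only enantiotopos selectivity is needed: both α-carbons are electronically identical CH2 groups, so there is no regiochemical bias to overcome, and the chair with two equatorial silyloxy groups offers the catalyst one rigid conformer. Silyl ethers are inert to the peracid and the lactone is not oxidised further.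

Step 4
Reactants: 4 (4R,6S)-4,6-bis(TBSO)oxepan-2-one
Product: 5 (3R,5S)-3,5-bis(TBSO)-6-hydroxy-N-methoxy-N-methylhexanamide
Conditions: MeNH(OMe)·HCl, AlMe3, CH2Cl2, 0 °C to rt; aq. potassium sodium tartrate
Reagents that add atoms: N,O-dimethylhydroxylamine hydrochloride, CNOC.Cl
Why: Aluminium-amide aminolysis of a lactone (Weinreb amide formation) cleaves the acyl–oxygen bond without a free basic alkoxide, so β-elimination at C6' and silyl migration from the C8' to the C9' oxygen are not expected.

Step 5
Reactants: 5 (3R,5S)-3,5-bis(TBSO)-6-hydroxy-N-methoxy-N-methylhexanamide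
Product: 6 (3R,5S)-3,5-bis(TBSO)-N-methoxy-N-methyl-6-oxohexanamide
Conditions: Dess–Martin periodinane, CH2Cl2, 0 °C to rt; used crude
Reagents that add atoms: none
Why: Dess–Martin oxidation of the primary C9' alcohol under non-basic conditions, under which the α-silyloxy aldehyde should keep its C8' configuration.

Step 6
Reactants: 6 (3R,5S)-3,5-bis(TBSO)-N-methoxy-N-methyl-6-oxohexanamide; 7 benzyltriphenylphosphonium chloride
Product: 9 (3R,5S)-3,5-bis(TBSO)-N-methoxy-N-methyl-7-phenylhept-6-enamide (E/Z mixture), via benzylidenetriphenylphosphorane 8 (not isolated)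
Conditions: 7 (1.2 equiv), NaN(SiMe3)2 (1.1 equiv), THF, 0 °C; then 6, −78 °C to 0 °C
Reagents that add atoms: none
Why: Wittig olefination with a semi-stabilised ylide, which attacks the aldehyde far faster than the Weinreb amide; a deficit of base relative to the salt protects the α-silyloxy centre, and the alkene geometry is irrelevant because the double bond is hydrogenated next.

Step 7
Reactants: 9 (3R,5S)-3,5-bis(TBSO)-N-methoxy-N-methyl-7-phenylhept-6-enamide
Product: 10 (3R,5R)-3,5-bis(TBSO)-N-methoxy-N-methyl-7-phenylheptanamide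
Conditions: H2 (1 atm), Pd/C (10 wt % palladium on carbon), EtOAc, rt
Reagents that add atoms: none
Why: Heterogeneous catalytic hydrogenation of a styrene, under which the silyl ethers, the allylic C–O bond and the N–O bond of the amide should survive in ethyl acetate at one atmosphere.

Step 8
Reactants: 10 (3R,5R)-3,5-bis(TBSO)-N-methoxy-N-methyl-7-phenylheptanamide
Product: 11 (3R,5R)-3,5-bis(TBSO)-7-phenylheptanal
Conditions: i-Bu2AlH, THF, −78 °C; aq. potassium sodium tartrate; used crude
Reagents that add atoms: none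
Why: Hydride reduction of a Weinreb amide stops at the aldehyde because the chelated tetrahedral aluminium adduct collapses only on work-up.

Step 9
Reactants: 11 (3R,5R)-3,5-bis(TBSO)-7-phenylheptanal
Product: 12 (4R,6S,8R)-6,8-bis(TBSO)-10-phenyldec-1-en-4-ol
Conditions: (+)-Ipc2BOMe [from (−)-α-pinene], allylMgBr, Et2O, 0 °C to rt; then 11, −78 °C; NaOH, H2O2
Reagents that add atoms: allylmagnesium bromide, C=CC[Mg]Br
Why: Brown allylboration through a chair-like six-membered transition state, in which this antipode of the isopinocampheyl reagent delivers allyl to the Re face of the aldehyde and so sets C4' as R (4',6'-anti) under reagent control, which should override the weak bias of the β-silyloxy group.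

Step 10
Reactants: 12 (4R,6S,8R)-6,8-bis(TBSO)-10-phenyldec-1-en-4-ol
Product: 13 (4R,6S,8R)-6,8-bis(TBSO)-10-phenyldec-1-en-4-yl acetate
Conditions: Ac2O, pyridine, DMAP (cat.), CH2Cl2, rt
Reagents that add atoms: acetic anhydride, CC(=O)OC(C)=O
Why: DMAP-catalysed acylation of a secondary alcohol, which takes place at oxygen with retention at C4'.

Step 11
Reactants: 14 acrolein
Product: 15 (S)-hexa-1,5-dien-3-ol
Conditions: (−)-Ipc2BOMe [from (+)-α-pinene], allylMgBr, Et2O, 0 °C to rt; then 14, −78 °C; NaOH, H2O2; careful distillation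
Reagents that add atoms: allylmagnesium bromide, C=CC[Mg]Br
Why: Brown allylboration with the antipodal reagent, which delivers allyl to the Si face of acrolein and gives the S carbinol that becomes C6.

Step 12
Reactants: 15 (S)-hexa-1,5-dien-3-ol
Product: 16 (S)-hexa-1,5-dien-3-yl prop-2-enoate
Conditions: acryloyl chloride, Et3N, DMAP (cat.), CH2Cl2, 0 °C
Reagents that add atoms: acryloyl chloride, C=CC(=O)Cl
Why: O-acylation of a secondary allylic alcohol with an acid chloride, which leaves the carbinol configuration untouched.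

Step 13
Reactants: 16 (S)-hexa-1,5-dien-3-yl prop-2-enoate
Product: 17 (S)-6-vinyl-5,6-dihydro-2H-pyran-2-one
Conditions: first-generation Grubbs catalyst RuCl2(=CHPh)(PCy3)2 (5 mol %), CH2Cl2 (0.01 M), 40 °C
Reagents that add atoms: none
Why: Ring-closing metathesis, in which the carbene loads at the unhindered allyl terminus and closes onto the acrylate to the six-membered enoate, whereas the butenolide would require loading at the hindered allylic vinyl group, which is therefore left for step 14.

Step 14
Reactants: 13 (4R,6S,8R)-6,8-bis(TBSO)-10-phenyldec-1-en-4-yl acetate; 17 (S)-6-vinyl-5,6-dihydro-2H-pyran-2-one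
Product: 18 (6S)-6-[(1E,4R,6S,8R)-4-acetoxy-6,8-bis(TBSO)-10-phenyldec-1-en-1-yl]-5,6-dihydro-2H-pyran-2-one
Conditions: second-generation Hoveyda–Grubbs catalyst RuCl2(H2IMes)(=CH–C6H4-2-Oi-Pr) (10 mol %), 17 (3 equiv), CH2Cl2, 40 °C
Reagents that add atoms: none
Why: Olefin cross-metathesis between a fast-reacting terminal alkene and a slowly dimerising, allylically oxygenated vinyl group, a pairing that favours the cross product and, through reversible secondary metathesis, the E isomer, while the endocyclic enoate and the esters are spectators.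

Step 15
Reactants: 18 (6S)-6-[(1E,4R,6S,8R)-4-acetoxy-6,8-bis(TBSO)-10-phenyldec-1-en-1-yl]-5,6-dihydro-2H-pyran-2-one
Product: 19 (6S)-6-[(1E,4R,6R,8R)-4-acetoxy-6,8-dihydroxy-10-phenyldec-1-en-1-yl]-5,6-dihydro-2H-pyran-2-one
Conditions: HF·pyridine, pyridine, THF, 0 °C to rt
Reagents that add atoms: none
Why: Fluoride-driven cleavage of the two secondary silyl ethers under pyridine-buffered, mildly acidic conditions, under which the acetate and the unsaturated lactone should persist and acetyl migration from O4' to O6', a base-promoted process, should be slow.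

**Compound list**

1 | cis,cis-cyclohexane-1,3,5-triol | O[C@@H]1C[C@H](O)C[C@H](O)C1 | starting material
2 | all-cis-3,5-bis(TBSO)cyclohexan-1-ol (meso) | O[C@@H]1C[C@H](O[Si](C)(C)C(C)(C)C)C[C@H](O[Si](C)(C)C(C)(C)C)C1 | intermediate
3 | meso cis-3,5-bis(TBSO)cyclohexan-1-one | O=C1C[C@H](O[Si](C)(C)C(C)(C)C)C[C@H](O[Si](C)(C)C(C)(C)C)C1 | intermediate
4 | (4R,6S)-4,6-bis(TBSO)oxepan-2-one | O=C1C[C@H](O[Si](C)(C)C(C)(C)C)C[C@H](O[Si](C)(C)C(C)(C)C)CO1 | intermediate
5 | (3R,5S)-3,5-bis(TBSO)-6-hydroxy-N-methoxy-N-methylhexanamide | CON(C)C(=O)C[C@H](O[Si](C)(C)C(C)(C)C)C[C@H](O[Si](C)(C)C(C)(C)C)CO | intermediate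
6 | (3R,5S)-3,5-bis(TBSO)-N-methoxy-N-methyl-6-oxohexanamide | CON(C)C(=O)C[C@H](O[Si](C)(C)C(C)(C)C)C[C@H](O[Si](C)(C)C(C)(C)C)C=O | intermediate
7 | benzyltriphenylphosphonium chloride | [Cl-].c1ccc(C[P+](c2ccccc2)(c2ccccc2)c2ccccc2)cc1 | starting material
8 | benzylidenetriphenylphosphorane | C(=P(c1ccccc1)(c1ccccc1)c1ccccc1)c1ccccc1 | intermediate (not isolated)
9 | (3R,5S)-3,5-bis(TBSO)-N-methoxy-N-methyl-7-phenylhept-6-enamide (E/Z mixture) | CON(C)C(=O)C[C@H](O[Si](C)(C)C(C)(C)C)C[C@H](O[Si](C)(C)C(C)(C)C)C=Cc1ccccc1 | intermediate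
10 | (3R,5R)-3,5-bis(TBSO)-N-methoxy-N-methyl-7-phenylheptanamide | CON(C)C(=O)C[C@H](O[Si](C)(C)C(C)(C)C)C[C@H](O[Si](C)(C)C(C)(C)C)CCc1ccccc1 | intermediate
11 | (3R,5R)-3,5-bis(TBSO)-7-phenylheptanal | O=CC[C@H](O[Si](C)(C)C(C)(C)C)C[C@H](O[Si](C)(C)C(C)(C)C)CCc1ccccc1 | intermediate
12 | (4R,6S,8R)-6,8-bis(TBSO)-10-phenyldec-1-en-4-ol | C=CC[C@@H](O)C[C@H](O[Si](C)(C)C(C)(C)C)C[C@H](O[Si](C)(C)C(C)(C)C)CCc1ccccc1 | intermediate
13 | (4R,6S,8R)-6,8-bis(TBSO)-10-phenyldec-1-en-4-yl acetate | C=CC[C@@H](OC(C)=O)C[C@H](O[Si](C)(C)C(C)(C)C)C[C@H](O[Si](C)(C)C(C)(C)C)CCc1ccccc1 | intermediate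
14 | acrolein | C=CC=O | starting material
15 | (S)-hexa-1,5-dien-3-ol | C=C[C@@H](O)CC=C | intermediate
16 | (S)-hexa-1,5-dien-3-yl prop-2-enoate | C=C[C@@H](OC(=O)C=C)CC=C | intermediate
17 | (S)-6-vinyl-5,6-dihydro-2H-pyran-2-one | C=C[C@@H]1CC=CC(=O)O1 | intermediate
18 | (6S)-6-[(1E,4R,6S,8R)-4-acetoxy-6,8-bis(TBSO)-10-phenyldec-1-en-1-yl]-5,6-dihydro-2H-pyran-2-one | CC(=O)O[C@H](C/C=C/[C@@H]1CC=CC(=O)O1)C[C@H](O[Si](C)(C)C(C)(C)C)C[C@H](O[Si](C)(C)C(C)(C)C)CCc1ccccc1 | intermediate
19 | (6S)-6-[(1E,4R,6R,8R)-4-acetoxy-6,8-dihydroxy-10-phenyldec-1-en-1-yl]-5,6-dihydro-2H-pyran-2-one | CC(=O)O[C@H](C/C=C/[C@@H]1CC=CC(=O)O1)C[C@H](O)C[C@H](O)CCc1ccccc1 | target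

**Step count**

Total steps: 15. Longest linear sequence: 12 (steps 1–10, 14, 15, from triol 1); the pyranone 17 takes 3 steps from acrolein.

**Steps most likely to fail, with fallbacks**

Step 3. The catalyst may discriminate poorly between the two enantiotopic methylenes of a ketone whose 3,5-substituents are bulky silyloxy groups and not alkyl groups, which would give a scalemic lactone that cannot be upgraded; slow oxidation of the hindered ketone is a second risk. The fallback does not desymmetrise at all but buys the C4'–C9' unit with both carbinol centres in place. It sets out from phosphonium salt 7 (as ylide 8) and the commercial statin side-chain building block tert-butyl 2-[(4R,6S)-6-(hydroxymethyl)-2,2-dimethyl-1,3-dioxan-4-yl]acetate F1, which carries the same syn-diol in the same absolute sense. Parikh–Doering oxidation (SO3·pyridine, DMSO, i-Pr2NEt) should give tert-butyl 2-[(4R,6S)-6-formyl-2,2-dimethyl-1,3-dioxan-4-yl]acetate F2. Wittig reaction with 8 should then give tert-butyl 2-[(4R,6S)-2,2-dimethyl-6-(2-phenylethenyl)-1,3-dioxan-4-yl]acetate F3, and hydrogenation (H2, Pd/C, EtOAc) tert-butyl 2-[(4R,6R)-2,2-dimethyl-6-(2-phenylethyl)-1,3-dioxan-4-yl]acetate F4. Acetonide removal (dilute aq. HCl, MeOH, rt) should give tert-butyl (3R,5R)-3,5-dihydroxy-7-phenylheptanoate F5, and silylation (TBSCl, imidazole, DMF) tert-butyl (3R,5R)-3,5-bis(TBSO)-7-phenylheptanoate F6. Reduction with excess i-Bu2AlH should give (3S,5R)-3,5-bis(TBSO)-7-phenylheptan-1-ol F7, and Dess–Martin oxidation returns to the route at aldehyde 11.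

Step 14. Unproductive homodimerisation of 13 and slow turnover of the allylically oxygenated vinyl lactone may leave conversion low or give E/Z mixtures, and ruthenium hydrides may isomerise the vinyl group. The fallback builds the pyranone on the chain and sets out from acetate 13. Cross-metathesis with crotonaldehyde (same ruthenium catalyst) should give (2E,5R,7S,9R)-7,9-bis(TBSO)-1-oxo-11-phenylundec-2-en-5-yl acetate F8. Allylboration with the reagent of step 11 (Si-face delivery, ethanolamine work-up to spare the acetate) should give (4S,5E,8R,10S,12R)-10,12-bis(TBSO)-4-hydroxy-14-phenyltetradeca-1,5-dien-8-yl acetate F9. Acryloylation (acryloyl chloride, Et3N, DMAP) should give (4S,5E,8R,10S,12R)-8-acetoxy-10,12-bis(TBSO)-14-phenyltetradeca-1,5-dien-4-yl prop-2-enoate F10, and ring-closing metathesis with RuCl2(=CHPh)(PCy3)2 closes the six-membered enoate and comes back to the route at 18.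

Step 9. Facial selectivity of the allyl transfer may be poor if the β-silyloxy group and the reagent oppose each other, which would give C4' epimers that are hard to separate. The fallback sets C4' by inversion and sets out from aldehyde 11. Allylboration with the antipodal reagent (that of step 11, Si-face delivery) should give (4S,6S,8R)-6,8-bis(TBSO)-10-phenyldec-1-en-4-ol F11. Mitsunobu esterification with acetic acid (PPh3, diisopropyl azodicarboxylate, AcOH, toluene, 0 °C) then inverts C4' and gives acetate 13 directly, where it rejoins the route.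

**Further compounds**

F1 | step 3 | tert-butyl 2-[(4R,6S)-6-(hydroxymethyl)-2,2-dimethyl-1,3-dioxan-4-yl]acetate | CC(C)(C)OC(=O)C[C@H]1C[C@@H](CO)OC(C)(C)O1
F2 | step 3 | tert-butyl 2-[(4R,6S)-6-formyl-2,2-dimethyl-1,3-dioxan-4-yl]acetate | CC(C)(C)OC(=O)C[C@H]1C[C@@H](C=O)OC(C)(C)O1
F3 | step 3 | tert-butyl 2-[(4R,6S)-2,2-dimethyl-6-(2-phenylethenyl)-1,3-dioxan-4-yl]acetate (E/Z mixture) | CC(C)(C)OC(=O)C[C@H]1C[C@@H](C=Cc2ccccc2)OC(C)(C)O1
F4 | step 3 | tert-butyl 2-[(4R,6R)-2,2-dimethyl-6-(2-phenylethyl)-1,3-dioxan-4-yl]acetate | CC(C)(C)OC(=O)C[C@H]1C[C@@H](CCc2ccccc2)OC(C)(C)O1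
F5 | step 3 | tert-butyl (3R,5R)-3,5-dihydroxy-7-phenylheptanoate | CC(C)(C)OC(=O)C[C@H](O)C[C@H](O)CCc1ccccc1
F6 | step 3 | tert-butyl (3R,5R)-3,5-bis(TBSO)-7-phenylheptanoate | CC(C)(C)OC(=O)C[C@H](O[Si](C)(C)C(C)(C)C)C[C@H](O[Si](C)(C)C(C)(C)C)CCc1ccccc1
F7 | step 3 | (3S,5R)-3,5-bis(TBSO)-7-phenylheptan-1-ol | OCC[C@H](O[Si](C)(C)C(C)(C)C)C[C@H](O[Si](C)(C)C(C)(C)C)CCc1ccccc1
F8 | step 14 | (2E,5R,7S,9R)-7,9-bis(TBSO)-1-oxo-11-phenylundec-2-en-5-yl acetate | CC(=O)O[C@H](C/C=C/C=O)C[C@H](O[Si](C)(C)C(C)(C)C)C[C@H](O[Si](C)(C)C(C)(C)C)CCc1ccccc1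
F9 | step 14 | (4S,5E,8R,10S,12R)-10,12-bis(TBSO)-4-hydroxy-14-phenyltetradeca-1,5-dien-8-yl acetate | CC(=O)O[C@H](C/C=C/[C@@H](O)CC=C)C[C@H](O[Si](C)(C)C(C)(C)C)C[C@H](O[Si](C)(C)C(C)(C)C)CCc1ccccc1
F10 | step 14 | (4S,5E,8R,10S,12R)-8-acetoxy-10,12-bis(TBSO)-14-phenyltetradeca-1,5-dien-4-yl prop-2-enoate | CC(=O)O[C@H](C/C=C/[C@@H](OC(=O)C=C)CC=C)C[C@H](O[Si](C)(C)C(C)(C)C)C[C@H](O[Si](C)(C)C(C)(C)C)CCc1ccccc1
F11 | step 9 | (4S,6S,8R)-6,8-bis(TBSO)-10-phenyldec-1-en-4-ol | C=CC[C@H](O)C[C@H](O[Si](C)(C)C(C)(C)C)C[C@H](O[Si](C)(C)C(C)(C)C)CCc1ccccc1
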